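Each half is a 2,3-seco-8,13-epoxylabdane. The route rests on reading the tetrahydropyran (ring C) of the diol half as a furan–oxyallyl [4+3] adduct: O, C8 and C13 with the two cis-diaxial methyls C16 and C17 (tied as a CH=CH bridge) are a furan, and C9–C11–C12 is an oxyallyl cation. The key step, an intramolecular cycloaddition of a chloromethyl ketone tethered to the furan through C10–C5–C6–C7, closes ring B and ring C at once and sets C8, C9 and C13; ozonolysis and desulfurisation then erase the bridge and the C11 carbonyl. The vinyl half arises likewise from 2,3-dimethylfuran, and the halves are joined by esterification.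

Key step: step 16

Remark: labdane numbering (C1–C20) is used for both halves; the two halves have opposite configurations at C13 in the target as drawn, and both are made as drawn (diol half from a 5-substituted furan, vinyl half from 2,3-dimethylfuran).

**Common fragment (steps 1–11)**

Step 1
Reactants: 1 2,4,4-trimethylcyclohex-2-en-1-one
Product: 2 (1S)-2,4,4-trimethylcyclohex-2-en-1-ol
Conditions: (R)-methyl-oxazaborolidine from diphenylprolinol [(R)-Me-CBS] (10 mol%), BH3·SMe2, THF, −20 °C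
Reagents that add atoms: none
Why: CBS reduction; with the methyl-bearing alkene arm as the large group the (R)-catalyst should deliver hydride to give the (S)-allylic alcohol.

Step 2
Reactants: 2 (1S)-2,4,4-trimethylcyclohex-2-en-1-ol
Product: 4 ethyl 2-[(1R)-2,6,6-trimethylcyclohex-2-en-1-yl]acetate, via mixed ketene acetal 3 (not isolated)
Conditions: MeC(OEt)3, EtCO2H (cat.), xylene, 140 °C, EtOH distilled off
Reagents that add atoms: triethyl orthoacetate CC(OCC)(OCC)OCC
Why: Johnson–Claisen rearrangement; the suprafacial [3,3] shift passes the carbinol configuration to the ring carbon next to the gem-dimethyl group (future C5), the new C–C bond forming on the face that carried oxygen.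

Step 3
Reactants: 4 ethyl 2-[(1R)-2,6,6-trimethylcyclohex-2-en-1-yl]acetate
Product: 5 2-[(1R)-2,6,6-trimethylcyclohex-2-en-1-yl]ethan-1-ol
Conditions: LiAlH4, Et2O, 0 °C
Reagents that add atoms: none
Why: Hydride reduction of the ester gives the C7 alcohol; the isolated alkene is inert.

Step 4
Reactants: 5 2-[(1R)-2,6,6-trimethylcyclohex-2-en-1-yl]ethan-1-ol
Product: 6 (6R)-6-(2-chloroethyl)-1,5,5-trimethylcyclohex-1-ene
Conditions: PPh3, CCl4, CH2Cl2, 40 °C
Reagents that add atoms: tetrachloromethane ClC(Cl)(Cl)Cl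
Why: Appel reaction; the primary chloride is a coupling handle that is inert to the oxidations, Lewis acid and enolate chemistry that follow.

Step 5
Reactants: 6 (6R)-6-(2-chloroethyl)-1,5,5-trimethylcyclohex-1-ene
Product: 7 (4R)-4-(2-chloroethyl)-3,5,5-trimethylcyclohex-2-en-1-one
Conditions: t-BuOOH (70% aq.), Rh2(cap)4 (dirhodium tetracaprolactamate, 1 mol%), K2CO3, CH2Cl2, rt
Reagents that add atoms: tert-butyl hydroperoxide CC(C)(C)OO
Why: Allylic oxidation at the ring CH2 next to the less substituted alkene carbon should give the β-methyl enone (C2 ketone); the hindered tertiary allylic C5–H is expected to react more slowly.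

Step 6
Reactants: 7 (4R)-4-(2-chloroethyl)-3,5,5-trimethylcyclohex-2-en-1-one
Product: 9 (4S,6R)-4-(2-chloroethyl)-6-hydroxy-3,5,5-trimethylcyclohex-2-en-1-one, via lithium dienolate 8 (not isolated)
Conditions: LiN(iPr)2 (LDA), THF, −78 °C; then 3-phenyl-2-(phenylsulfonyl)oxaziridine, −78 °C; aq. NH4Cl
Reagents that add atoms: 3-phenyl-2-(phenylsulfonyl)oxaziridine O1N(S(=O)(=O)c2ccccc2)C1c1ccccc1
Why: Kinetic α'-deprotonation and electrophilic enolate hydroxylation mark C3 for the later ring opening; attack anti to the pseudoaxial chloroethyl chain is expected, and this temporary stereocenter is destroyed in step 8.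

Step 7
Reactants: 9 (4S,6R)-4-(2-chloroethyl)-6-hydroxy-3,5,5-trimethylcyclohex-2-en-1-one
Product: 10 (2R,4S,5R)-4-(2-chloroethyl)-2-hydroxy-3,3,5-trimethyl-5-(2-methylprop-2-en-1-yl)cyclohexan-1-one
Conditions: TiCl4 (2.2 equiv), CH2Cl2, −78 °C; then CH2=C(Me)CH2SiMe3 (3 equiv), −78 → −40 °C
Reagents that add atoms: trimethyl(2-methylprop-2-en-1-yl)silane C=C(C)C[Si](C)(C)C
Why: Hosomi–Sakurai conjugate allylation of the TiCl4-chelated ketol; the silane should add to the β-carbon (C10) on the face opposite the pseudoaxial chloroethyl chain, setting the quaternary centre with the new arm trans to that chain.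

Step 8
Reactants: 10 (2R,4S,5R)-4-(2-chloroethyl)-2-hydroxy-3,3,5-trimethyl-5-(2-methylprop-2-en-1-yl)cyclohexan-1-one
Product: 11 methyl (3R,4S)-6-chloro-3-methyl-4-(2-methyl-1-oxopropan-2-yl)-3-(2-methylprop-2-en-1-yl)hexanoate
Conditions: Pb(OAc)4, MeOH/toluene 1:1, 0 °C
Reagents that add atoms: methanol CO
Why: Criegee-type cleavage of the α-ketol in methanol opens ring A between C2 and C3, the ketone carbon leaving as the methyl ester and the carbinol carbon as the aldehyde, so the two termini are differentiated.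

Step 9
Reactants: 11 methyl (3R,4S)-6-chloro-3-methyl-4-(2-methyl-1-oxopropan-2-yl)-3-(2-methylprop-2-en-1-yl)hexanoate
Product: 12 (3S,4R)-3-(2-chloroethyl)-6-methoxy-2,2,4-trimethyl-4-(2-methylprop-2-en-1-yl)-6-oxohexanoic acid
Conditions: NaClO2, NaH2PO4, 2-methyl-2-butene, t-BuOH/H2O, rt
Reagents that add atoms: sodium chlorite [Na+].[O-]Cl=O
Why: Pinnick oxidation of the non-enolisable neopentyl aldehyde; the scavenger protects the methallyl alkene from hypochlorite.

Step 10
Reactants: 12 (3S,4R)-3-(2-chloroethyl)-6-methoxy-2,2,4-trimethyl-4-(2-methylprop-2-en-1-yl)-6-oxohexanoic acid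
Product: 13 1-methyl 6-[2-(trimethylsilyl)ethyl] (3R,4S)-4-(2-chloroethyl)-3,5,5-trimethyl-3-(2-methylprop-2-en-1-yl)hexanedioate
Conditions: Me3SiCH2CH2OC(=NH)CCl3, toluene, 100 °C
Reagents that add atoms: 2-(trimethylsilyl)ethyl 2,2,2-trichloroacetimidate C[Si](C)(C)CCOC(=N)C(Cl)(Cl)Cl
Why: Promoter-free trichloroacetimidate esterification, in which the hindered acid acts as the nucleophile, installs a fluoride-labile ester orthogonal to the methyl ester without acid that could add to the alkene.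

Step 11
Reactants: 13 1-methyl 6-[2-(trimethylsilyl)ethyl] (3R,4S)-4-(2-chloroethyl)-3,5,5-trimethyl-3-(2-methylprop-2-en-1-yl)hexanedioate
Product: 14 1-methyl 6-[2-(trimethylsilyl)ethyl] (3R,4S)-4-(2-chloroethyl)-3,5,5-trimethyl-3-(2-oxopropyl)hexanedioate
Conditions: O3, CH2Cl2/MeOH, −78 °C; then Me2S
Reagents that add atoms: ozone O=[O+][O-]
Why: Ozonolysis of the only alkene unmasks the C11 methyl ketone (C9–C11–C12 arm) before any furan is present.

**Furan for the diol half (steps 12–13)**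

Step 12
Reactants: 15 D-glucal
Product: 16 (1R)-1-(furan-2-yl)ethane-1,2-diol
Conditions: InCl3·3H2O (10 mol%), MeCN, rt
Reagents that add atoms: none
Why: Lewis-acid-induced allylic (Ferrier-type) ring opening and cyclodehydration of the glycal gives the furan; C5 of the sugar is untouched and becomes C14 (R).

Step 13
Reactants: 16 (1R)-1-(furan-2-yl)ethane-1,2-diol
Product: 17 2-[(4R)-2,2-dimethyl-1,3-dioxolan-4-yl]furan
Conditions: Me2C(OMe)2, pyridinium p-toluenesulfonate (cat.), acetone, rt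
Reagents that add atoms: 2,2-dimethoxypropane COC(C)(C)OC
Why: Acetonide formation by transketalisation under mild acid that the furan tolerates.

**Diol half (steps 14–19)**

Step 14
Reactants: 17 2-[(4R)-2,2-dimethyl-1,3-dioxolan-4-yl]furan; 14 1-methyl 6-[2-(trimethylsilyl)ethyl] (3R,4S)-4-(2-chloroethyl)-3,5,5-trimethyl-3-(2-oxopropyl)hexanedioate
Product: 20 1-methyl 6-[2-(trimethylsilyl)ethyl] (3R,4S)-4-{2-[5-((4R)-2,2-dimethyl-1,3-dioxolan-4-yl)furan-2-yl]ethyl}-3,5,5-trimethyl-3-(2-oxopropyl)hexanedioate, via 5-lithiofuran 18 (not isolated), via furylzinc chloride 19 (not isolated)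
Conditions: 17, n-BuLi, THF, −78 → 0 °C; ZnCl2, 0 °C → rt; then 14, Pd2(dba)3 (2 mol%), PCyp3 (8 mol%), N-methylimidazole, THF/NMP, 80 °C
Reagents that add atoms: none
Why: Negishi sp3–sp2 coupling; the electron-rich trialkylphosphine lets zerovalent palladium add to the unactivated primary C–Cl bond faster than β-hydride elimination, and the arylzinc leaves ketone and esters alone.

Step 15
Reactants: 20 1-methyl 6-[2-(trimethylsilyl)ethyl] (3R,4S)-4-{2-[5-((4R)-2,2-dimethyl-1,3-dioxolan-4-yl)furan-2-yl]ethyl}-3,5,5-trimethyl-3-(2-oxopropyl)hexanedioate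
Product: 22 1-methyl 6-[2-(trimethylsilyl)ethyl] (3R,4S)-3-(3-chloro-2-oxopropyl)-4-{2-[5-((4R)-2,2-dimethyl-1,3-dioxolan-4-yl)furan-2-yl]ethyl}-3,5,5-trimethylhexanedioate, via lithium enolate 21 (not isolated)
Conditions: LDA (1.05 equiv), THF, −78 °C; then TsCl, −78 °C
Reagents that add atoms: 4-methylbenzenesulfonyl chloride Cc1ccc(cc1)S(=O)(=O)Cl
Why: Kinetic enolisation at the methyl group and chlorine transfer from the sulfonyl chloride give the α-chloroketone without an electrophilic halogen source that would attack the furan.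

Step 16
Reactants: 22 1-methyl 6-[2-(trimethylsilyl)ethyl] (3R,4S)-3-(3-chloro-2-oxopropyl)-4-{2-[5-((4R)-2,2-dimethyl-1,3-dioxolan-4-yl)furan-2-yl]ethyl}-3,5,5-trimethylhexanedioate
Product: 24 diol-half cycloadduct (ring B trans-fused to an 8-oxabicyclo[3.2.1]oct-6-en-3-one), via oxyallyl cation 23 (not isolated)
Conditions: Et3N (3 equiv), CF3CH2OH, 0.005 M, rt; then DBU (cat.), toluene, rt (C9 equilibration)
Reagents that add atoms: none
Why: Triethylamine in the ionising, weakly nucleophilic fluoro alcohol enolises the chloroketone towards C9 and the enolate loses chloride to give the Z-configured 2-oxyallyl cation 23 (C9–C11–C12), which the tethered furan traps across its 2,5-positions (C8 and C13) in a [4+3] cycloaddition; the closest known reaction type is the intramolecular furan–oxyallyl cycloaddition of α-haloketones under base/fluoro-alcohol conditions. Ring B closes 6-exo by the C8–C9 bond through the four-atom tether C10–C5–C6–C7, and the C12–C13 bond closes the oxygen-bridged seven-membered ring, that is the pyranone O–C8–C9–C11–C12–C13 carrying C16=C17 as its etheno bridge. C8 and C13 are set together by the furan face that is attacked, which the chair-like tether fixes with the CMe2CO2R group at C5 equatorial and C20 axial; C9 is set by the compact transition state of the Z-oxyallyl, which puts C10 equatorial on the new pyranone and so gives the trans ring fusion. Only the trans-fused adduct from this chair has the required array (bridge carbon C17 syn to C20, H9 anti to C20), and a C9 epimer formed through an extended transition state should be drained into it by the DBU equilibration because C9 is α to the ketone. The step needs capture by the furan rather than by solvent or ester oxygen, which high dilution, the gem-disubstituted tether and the electron-rich 2,5-dialkylfuran should secure; C14 is a spectator.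

Step 17
Reactants: 24 diol-half cycloadduct
Product: 25 diol-half 16,17-dialdehyde 11-ketone
Conditions: O3, CH2Cl2/MeOH, −78 °C; then Me2S
Reagents that add atoms: ozone O=[O+][O-]
Why: Ozonolysis of the strained bridge alkene, the only C=C left, releases C16 and C17 as cis-diaxial, non-enolisable aldehydes on the pyranone.

Step 18
Reactants: 25 diol-half 16,17-dialdehyde 11-ketone
Product: 26 diol-half 11,16,17-tris(1,3-dithiolane) 14,15-diol
Conditions: HSCH2CH2SH (excess), BF3·OEt2, CH2Cl2, −20 → 0 °C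
Reagents that add atoms: ethane-1,2-dithiol SCCS
Why: Lewis-acid dithioacetalisation of all three carbonyls; the acetonide is exchanged off under the same conditions (acetone leaves as its dithioketal), which frees the 14,15-diol.

Step 19
Reactants: 26 diol-half 11,16,17-tris(1,3-dithiolane) 14,15-diol
Product: 27 diol-half monomer (C2 methyl ester, C3 2-(trimethylsilyl)ethyl ester, free 14,15-diol)
Conditions: Raney Ni (W-2), EtOH, 60 °C
Reagents that add atoms: none
Why: Mozingo-type desulfurisation turns C16 and C17 into the two cis methyls and C11 into CH2; esters, ethers and the diol are inert.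

**Vinyl half (steps 20–28)**

Step 20
Reactants: 28 2,3-dimethylfuran; 14 1-methyl 6-[2-(trimethylsilyl)ethyl] (3R,4S)-4-(2-chloroethyl)-3,5,5-trimethyl-3-(2-oxopropyl)hexanedioate
Product: 31 1-methyl 6-[2-(trimethylsilyl)ethyl] (3R,4S)-4-[2-(4,5-dimethylfuran-2-yl)ethyl]-3,5,5-trimethyl-3-(2-oxopropyl)hexanedioate, via 5-lithio-2,3-dimethylfuran 29 (not isolated), via furylzinc chloride 30 (not isolated)
Conditions: 28, n-BuLi, THF, −78 → 0 °C; ZnCl2; then 14, Pd2(dba)3 (2 mol%), PCyp3 (8 mol%), N-methylimidazole, THF/NMP, 80 °C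
Reagents that add atoms: none
Why: Same Negishi coupling as step 14; lithiation occurs at the only free α-position of the furan.

Step 21
Reactants: 31 1-methyl 6-[2-(trimethylsilyl)ethyl] (3R,4S)-4-[2-(4,5-dimethylfuran-2-yl)ethyl]-3,5,5-trimethyl-3-(2-oxopropyl)hexanedioate
Product: 33 1-methyl 6-[2-(trimethylsilyl)ethyl] (3R,4S)-3-(3-chloro-2-oxopropyl)-4-[2-(4,5-dimethylfuran-2-yl)ethyl]-3,5,5-trimethylhexanedioate, via lithium enolate 32 (not isolated)
Conditions: LDA (1.05 equiv), THF, −78 °C; then TsCl, −78 °C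
Reagents that add atoms: 4-methylbenzenesulfonyl chloride Cc1ccc(cc1)S(=O)(=O)Cl
Why: Kinetic enolate chlorination as in step 15.

Step 22
Reactants: 33 1-methyl 6-[2-(trimethylsilyl)ethyl] (3R,4S)-3-(3-chloro-2-oxopropyl)-4-[2-(4,5-dimethylfuran-2-yl)ethyl]-3,5,5-trimethylhexanedioate
Product: 35 vinyl-half cycloadduct (bridge C17H=C14(CH3) and bridgehead methyl C16 on C13), via oxyallyl cation 34 (not isolated)
Conditions: Et3N (3 equiv), CF3CH2OH, 0.005 M, rt; then DBU (cat.), toluene, rt
Reagents that add atoms: none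
Why: Intramolecular furan–oxyallyl [4+3] cycloaddition under the same tether control as step 16; here the furan 3-carbon that carries the methyl becomes C14 syn-axial to C17, which gives the C13 configuration of the vinyl half.

Step 23
Reactants: 35 vinyl-half cycloadduct
Product: 36 vinyl-half 17-aldehyde 11,14-diketone
Conditions: O3, CH2Cl2/MeOH, −78 °C; then Me2S
Reagents that add atoms: ozone O=[O+][O-]
Why: Ozonolysis of the trisubstituted bridge alkene gives an aldehyde at C17 and a methyl ketone at C14, so the two bridge carbons are differentiated.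

Step 24
Reactants: 36 vinyl-half 17-aldehyde 11,14-diketone
Product: 37 vinyl-half 11,17-bis(1,3-dithiolane) 14-ketone
Conditions: HSCH2CH2SH (2.5 equiv), BF3·OEt2, CH2Cl2, −40 → −20 °C
Reagents that add atoms: ethane-1,2-dithiol SCCS
Why: Chemoselective dithioacetalisation of the aldehyde and the unhindered ring ketone; the methyl ketone on the fully substituted, oxygen-bearing C13 should react far more slowly.

Step 25
Reactants: 37 vinyl-half 11,17-bis(1,3-dithiolane) 14-ketone
Product: 38 vinyl-half 13-acetyl compound (C17 methyl, C11 methylene)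
Conditions: Raney Ni (W-2, acetone-washed), EtOH, rt
Reagents that add atoms: none
Why: Raney nickel desulfurisation; the deactivated catalyst at room temperature should leave the hindered ketone unreduced.

Step 26
Reactants: 38 vinyl-half 13-acetyl compound
Product: 40 vinyl-half enol triflate, via potassium enolate 39 (not isolated)
Conditions: KN(SiMe3)2, THF, −78 °C; then PhNTf2, −78 → 0 °C
Reagents that add atoms: N-phenylbis(trifluoromethanesulfonimide) FC(F)(F)S(=O)(=O)N(c1ccccc1)S(=O)(=O)C(F)(F)F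
Why: The ketone can enolise only towards its methyl group (C13 is quaternary), so O-triflation gives a single terminal enol triflate.

Step 27
Reactants: 40 vinyl-half enol triflate
Product: 41 vinyl-half diester (13-vinyl)
Conditions: Pd(OAc)2 (5 mol%), PPh3, HCO2H, Bu3N, DMF, 60 °C
Reagents that add atoms: none
Why: Formate reduction of the vinyl triflate (oxidative addition to zerovalent palladium, formate exchange, decarboxylation, reductive elimination) gives the C14=C15 vinyl group without touching the esters.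

Step 28
Reactants: 41 vinyl-half diester
Product: 42 vinyl-half C3 acid (C2 methyl ester)
Conditions: Bu4NF, THF, 0 °C → rt; aq. NH4Cl
Reagents that add atoms: none
Why: Fluoride-induced β-elimination cleaves only the 2-(trimethylsilyl)ethyl ester, freeing the hindered C3 acid under non-acidic conditions that spare the tertiary allylic ether.

**Union and deprotection (steps 29–31)**

Step 29
Reactants: 42 vinyl-half C3 acid; 27 diol-half monomer
Product: 44 protected dimer (C15–O ester link), via acid chloride 43 (not isolated)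
Conditions: 42, Me2C=C(Cl)NMe2, CH2Cl2, 0 °C → rt; then 27, DMAP, pyridine, 40 °C
Reagents that add atoms: none
Why: Neutral acid chloride formation with the α-chloroenamine followed by DMAP acylation; the hindered acyl chloride should take the primary C15 hydroxyl and not the secondary C14 hydroxyl next to the quaternary C13.

Step 30
Reactants: 44 protected dimer
Product: 45 dimer with free diol-half C3 acid (two methyl esters left)
Conditions: Bu4NF, AcOH (1 equiv), THF, 0 °C → rt; aq. NH4Cl
Reagents that add atoms: none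
Why: Fluoride cleavage of the remaining 2-(trimethylsilyl)ethyl ester; the buffer should suppress acyl migration of the hindered inter-unit ester.

Step 31
Reactants: 45 dimer with free diol-half C3 acid
Product: 46 CNP0107285.3 (target)
Conditions: Me3SnOH, ClCH2CH2Cl, 80 °C; dilute aq. HCl work-up
Reagents that add atoms: trimethyltin hydroxide C[Sn](C)(C)O
Why: Tin hydroxide hydrolysis is selective for the two unhindered CH2CO2Me groups and should leave the pivalate-like inter-unit ester and the vinyl group intact.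

**Compound list**

1 | 2,4,4-trimethylcyclohex-2-en-1-one | CC1=CC(C)(C)CCC1=O | starting material
2 | (1S)-2,4,4-trimethylcyclohex-2-en-1-ol | O[C@H]1CCC(C)(C)C=C1C | intermediate
3 | 1-ethoxyvinyl ether of 2 (mixed ketene acetal) | C=C(OCC)O[C@H]1CCC(C)(C)C=C1C | intermediate
4 | ethyl 2-[(1R)-2,6,6-trimethylcyclohex-2-en-1-yl]acetate | CCOC(=O)C[C@H]1C(C)=CCCC1(C)C | intermediate
5 | 2-[(1R)-2,6,6-trimethylcyclohex-2-en-1-yl]ethan-1-ol | OCC[C@H]1C(C)=CCCC1(C)C | intermediate
6 | (6R)-6-(2-chloroethyl)-1,5,5-trimethylcyclohex-1-ene | ClCC[C@H]1C(C)=CCCC1(C)C | intermediate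
7 | (4R)-4-(2-chloroethyl)-3,5,5-trimethylcyclohex-2-en-1-one | O=C1C=C(C)[C@H](CCCl)C(C)(C)C1 | intermediate
8 | cross-conjugated lithium dienolate of 7 | [Li]OC1=CC(C)(C)[C@@H](CCCl)C(C)=C1 | intermediate
9 | (4S,6R)-4-(2-chloroethyl)-6-hydroxy-3,5,5-trimethylcyclohex-2-en-1-one (OH trans to the chloroethyl chain) | O=C1C=C(C)[C@H](CCCl)C(C)(C)[C@H]1O | intermediate
10 | (2R,4S,5R)-4-(2-chloroethyl)-2-hydroxy-3,3,5-trimethyl-5-(2-methylprop-2-en-1-yl)cyclohexan-1-one (methallyl trans to chloroethyl) | O=C1C[C@@](C)(CC(C)=C)[C@H](CCCl)C(C)(C)[C@H]1O | intermediate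
11 | methyl (3R,4S)-6-chloro-3-methyl-4-(2-methyl-1-oxopropan-2-yl)-3-(2-methylprop-2-en-1-yl)hexanoate | COC(=O)C[C@@](C)(CC(C)=C)[C@H](CCCl)C(C)(C)C=O | intermediate
12 | (3S,4R)-3-(2-chloroethyl)-6-methoxy-2,2,4-trimethyl-4-(2-methylprop-2-en-1-yl)-6-oxohexanoic acid | COC(=O)C[C@@](C)(CC(C)=C)[C@H](CCCl)C(C)(C)C(=O)O | intermediate
13 | 1-methyl 6-[2-(trimethylsilyl)ethyl] (3R,4S)-4-(2-chloroethyl)-3,5,5-trimethyl-3-(2-methylprop-2-en-1-yl)hexanedioate | COC(=O)C[C@@](C)(CC(C)=C)[C@H](CCCl)C(C)(C)C(=O)OCC[Si](C)(C)C | intermediate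
14 | 1-methyl 6-[2-(trimethylsilyl)ethyl] (3R,4S)-4-(2-chloroethyl)-3,5,5-trimethyl-3-(2-oxopropyl)hexanedioate | COC(=O)C[C@@](C)(CC(C)=O)[C@H](CCCl)C(C)(C)C(=O)OCC[Si](C)(C)C | intermediate
15 | D-glucal | C1=CO[C@@H]([C@H]([C@@H]1O)O)CO | starting material
16 | (1R)-1-(furan-2-yl)ethane-1,2-diol | OC[C@@H](O)c1ccco1 | intermediate
17 | 2-[(4R)-2,2-dimethyl-1,3-dioxolan-4-yl]furan | CC1(C)OC[C@@H](O1)c1ccco1 | intermediate
18 | 5-lithio derivative of 17 | CC1(C)OC[C@@H](O1)c1ccc([Li])o1 | intermediate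
19 | furylzinc chloride from 18 | CC1(C)OC[C@@H](O1)c1ccc([Zn]Cl)o1 | intermediate
20 | 1-methyl 6-[2-(trimethylsilyl)ethyl] (3R,4S)-4-{2-[5-((4R)-2,2-dimethyl-1,3-dioxolan-4-yl)furan-2-yl]ethyl}-3,5,5-trimethyl-3-(2-oxopropyl)hexanedioate | CC1(C)OC[C@@H](O1)c1ccc(CC[C@H](C(C)(C)C(=O)OCC[Si](C)(C)C)[C@@](C)(CC(=O)OC)CC(C)=O)o1 | intermediate
21 | terminal lithium enolate of 20 | CC1(C)OC[C@@H](O1)c1ccc(CC[C@H](C(C)(C)C(=O)OCC[Si](C)(C)C)[C@@](C)(CC(=O)OC)CC(=C)O[Li])o1 | intermediate
22 | 1-methyl 6-[2-(trimethylsilyl)ethyl] (3R,4S)-3-(3-chloro-2-oxopropyl)-4-{2-[5-((4R)-2,2-dimethyl-1,3-dioxolan-4-yl)furan-2-yl]ethyl}-3,5,5-trimethylhexanedioate | CC1(C)OC[C@@H](O1)c1ccc(CC[C@H](C(C)(C)C(=O)OCC[Si](C)(C)C)[C@@](C)(CC(=O)OC)CC(=O)CCl)o1 | intermediate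
23 | Z-oxyallyl cation (zwitterion) from 22, C9–C11–C12 | CC1(C)OC[C@@H](O1)c1ccc(CC[C@H](C(C)(C)C(=O)OCC[Si](C)(C)C)[C@@](C)(CC(=O)OC)/C=C(\[O-])[CH2+])o1 | intermediate
24 | diol-half cycloadduct: 8,13-epoxy-11-oxo tricycle with C16=C17 as CH=CH bridge between C13 and C8; C2 methyl ester, C3 2-(trimethylsilyl)ethyl ester, 14,15-O-isopropylidene; H5 and H9 on one face, C20 and the bridge on the other, trans ring fusion, 14R | CC1(C)OC[C@@H](O1)[C@]3(C=C5)CC(=O)[C@H]4[C@](C)(CC(=O)OC)[C@@H](C(C)(C)C(=O)OCC[Si](C)(C)C)CC[C@]45O3 | intermediate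
25 | diol-half 16,17-dialdehyde 11-ketone (formyl groups cis on the pyranone) | CC1(C)OC[C@@H](O1)[C@]3(C=O)CC(=O)[C@H]4[C@](C)(CC(=O)OC)[C@@H](C(C)(C)C(=O)OCC[Si](C)(C)C)CC[C@]4(C=O)O3 | intermediate
26 | diol-half 11,16,17-tris(1,3-dithiolane) 14,15-diol | OC[C@@H](O)[C@]3(C5SCCS5)CC5(SCCS5)[C@H]4[C@](C)(CC(=O)OC)[C@@H](C(C)(C)C(=O)OCC[Si](C)(C)C)CC[C@]4(C5SCCS5)O3 | intermediate
27 | diol-half monomer: 2,3-seco-8,13-epoxy-14,15-dihydroxylabdane-2,3-dioic acid 2-methyl 3-[2-(trimethylsilyl)ethyl] diester (C16 and C17 cis, 14R) | OC[C@@H](O)[C@]3(C)CC[C@H]4[C@](C)(CC(=O)OC)[C@@H](C(C)(C)C(=O)OCC[Si](C)(C)C)CC[C@]4(C)O3 | intermediate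
28 | 2,3-dimethylfuran | Cc1occc1C | starting material
29 | 5-lithio-2,3-dimethylfuran | Cc1oc([Li])cc1C | intermediate
30 | (4,5-dimethylfuran-2-yl)zinc chloride | Cc1oc([Zn]Cl)cc1C | intermediate
31 | 1-methyl 6-[2-(trimethylsilyl)ethyl] (3R,4S)-4-[2-(4,5-dimethylfuran-2-yl)ethyl]-3,5,5-trimethyl-3-(2-oxopropyl)hexanedioate | Cc1oc(CC[C@H](C(C)(C)C(=O)OCC[Si](C)(C)C)[C@@](C)(CC(=O)OC)CC(C)=O)cc1C | intermediate
32 | terminal lithium enolate of 31 | Cc1oc(CC[C@H](C(C)(C)C(=O)OCC[Si](C)(C)C)[C@@](C)(CC(=O)OC)CC(=C)O[Li])cc1C | intermediate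
33 | 1-methyl 6-[2-(trimethylsilyl)ethyl] (3R,4S)-3-(3-chloro-2-oxopropyl)-4-[2-(4,5-dimethylfuran-2-yl)ethyl]-3,5,5-trimethylhexanedioate | Cc1oc(CC[C@H](C(C)(C)C(=O)OCC[Si](C)(C)C)[C@@](C)(CC(=O)OC)CC(=O)CCl)cc1C | intermediate
34 | Z-oxyallyl cation (zwitterion) from 33 | Cc1oc(CC[C@H](C(C)(C)C(=O)OCC[Si](C)(C)C)[C@@](C)(CC(=O)OC)/C=C(\[O-])[CH2+])cc1C | intermediate
35 | vinyl-half cycloadduct: 8,13-epoxy-11-oxo tricycle with bridge C17H=C14(CH3) between C8 and C13, C16 methyl on C13; diester as in 24 | CC(=C5)[C@@]1(C)CC(=O)[C@H]2[C@](C)(CC(=O)OC)[C@@H](C(C)(C)C(=O)OCC[Si](C)(C)C)CC[C@]25O1 | intermediate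
36 | vinyl-half 17-aldehyde 11,14-diketone (13-acetyl cis to 8-formyl) | CC(=O)[C@@]1(C)CC(=O)[C@H]2[C@](C)(CC(=O)OC)[C@@H](C(C)(C)C(=O)OCC[Si](C)(C)C)CC[C@]2(C=O)O1 | intermediate
37 | vinyl-half 11,17-bis(1,3-dithiolane) 14-ketone | CC(=O)[C@@]1(C)CC5(SCCS5)[C@H]2[C@](C)(CC(=O)OC)[C@@H](C(C)(C)C(=O)OCC[Si](C)(C)C)CC[C@]2(C5SCCS5)O1 | intermediate
38 | vinyl-half 13-acetyl compound (acetyl cis to C17 methyl) | CC(=O)[C@@]1(C)CC[C@H]2[C@](C)(CC(=O)OC)[C@@H](C(C)(C)C(=O)OCC[Si](C)(C)C)CC[C@]2(C)O1 | intermediate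
39 | potassium enolate of 38 | C=C(O[K])[C@@]1(C)CC[C@H]2[C@](C)(CC(=O)OC)[C@@H](C(C)(C)C(=O)OCC[Si](C)(C)C)CC[C@]2(C)O1 | intermediate
40 | vinyl-half enol triflate (C14 triflate, C14=C15) | C=C(OS(=O)(=O)C(F)(F)F)[C@@]1(C)CC[C@H]2[C@](C)(CC(=O)OC)[C@@H](C(C)(C)C(=O)OCC[Si](C)(C)C)CC[C@]2(C)O1 | intermediate
41 | vinyl-half diester: 2,3-seco-8,13-epoxylabd-14-ene-2,3-dioic acid 2-methyl 3-[2-(trimethylsilyl)ethyl] diester (vinyl cis to C17) | C=C[C@@]1(C)CC[C@H]2[C@](C)(CC(=O)OC)[C@@H](C(C)(C)C(=O)OCC[Si](C)(C)C)CC[C@]2(C)O1 | intermediate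
42 | vinyl-half C3 acid, C2 methyl ester | C=C[C@@]1(C)CC[C@H]2[C@](C)(CC(=O)OC)[C@@H](C(C)(C)C(=O)O)CC[C@]2(C)O1 | intermediate
43 | C3 acid chloride of 42 | C=C[C@@]1(C)CC[C@H]2[C@](C)(CC(=O)OC)[C@@H](C(C)(C)C(=O)Cl)CC[C@]2(C)O1 | intermediate
44 | protected dimer (C3 of vinyl half esterified to O15 of diol half; two methyl esters, one 2-(trimethylsilyl)ethyl ester) | C=C[C@@]1(C)CC[C@H]2[C@](C)(CC(=O)OC)[C@@H](C(C)(C)C(=O)OC[C@@H](O)[C@]3(C)CC[C@H]4[C@](C)(CC(=O)OC)[C@@H](C(C)(C)C(=O)OCC[Si](C)(C)C)CC[C@]4(C)O3)CC[C@]2(C)O1 | intermediate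
45 | dimer with free diol-half C3 acid, two C2 methyl esters | C=C[C@@]1(C)CC[C@H]2[C@](C)(CC(=O)OC)[C@@H](C(C)(C)C(=O)OC[C@@H](O)[C@]3(C)CC[C@H]4[C@](C)(CC(=O)OC)[C@@H](C(C)(C)C(=O)O)CC[C@]4(C)O3)CC[C@]2(C)O1 | intermediate
46 | CNP0107285.3 | C=C[C@@]1(C)CC[C@H]2[C@](C)(CC(=O)O)[C@@H](C(C)(C)C(=O)OC[C@@H](O)[C@]3(C)CC[C@H]4[C@](C)(CC(=O)O)[C@@H](C(C)(C)C(=O)O)CC[C@]4(C)O3)CC[C@]2(C)O1 | target

**Summary**

Total step count: 31. Longest linear sequence: 23 steps (steps 1–11, 20–28, 29–31).

Steps most likely to fail: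

1. Step 16 (and its twin, step 22). The monosubstituted oxyallyl cation may be captured by the fluoro alcohol or an ester oxygen, or collapse by Favorskii-type pathways, before the six-membered ring closes. Fallback: from 22, a second enolate chlorination (LDA, then TsCl, −78 °C) would give the dichloromethyl ketone F1. With Et3N in CF3CH2OH this ionises to a chlorine-stabilised, longer-lived oxyallyl cation of the kind known to add more efficiently to furans, giving the 12-chloro cycloadduct F2 (C12 epimers). Zn/Cu couple with NH4Cl in MeOH then removes the chlorine and the route is rejoined at 24.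

2. Step 7. Conjugate allylation may stall because the β-carbon is shielded by the syn-axial ring methyl and the neighbouring chain, while HCl from the free hydroxyl consumes the silane.

3. Step 14 (and its twin, step 20). Oxidative addition of the unactivated alkyl chloride may be slow, so that β-hydride elimination or biaryl formation takes over. Fallback with reversed polarity: from 14, NaI in acetone would give the iodide F3, and zinc dust/LiCl in THF would insert to give the alkylzinc iodide F4. Furan 17 is brominated through 18 (n-BuLi, then BrCl2CCCl2Br) to the bromofuran F5. Coupling of F4 with F5 under Pd(OAc)2 and 2-dicyclohexylphosphino-2',6'-dimethoxybiphenyl in THF returns to 20.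

Further compounds
F1 | step 16 | 1-methyl 6-[2-(trimethylsilyl)ethyl] (3R,4S)-3-(3,3-dichloro-2-oxopropyl)-4-{2-[5-((4R)-2,2-dimethyl-1,3-dioxolan-4-yl)furan-2-yl]ethyl}-3,5,5-trimethylhexanedioate | CC1(C)OC[C@@H](O1)c1ccc(CC[C@H](C(C)(C)C(=O)OCC[Si](C)(C)C)[C@@](C)(CC(=O)OC)CC(=O)C(Cl)Cl)o1
F2 | step 16 | 12-chloro derivative of cycloadduct 24 (C12 epimers, configuration at C12 left open) | CC1(C)OC[C@@H](O1)[C@]3(C=C5)C(Cl)C(=O)[C@H]4[C@](C)(CC(=O)OC)[C@@H](C(C)(C)C(=O)OCC[Si](C)(C)C)CC[C@]45O3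
F3 | step 14 | 1-methyl 6-[2-(trimethylsilyl)ethyl] (3R,4S)-4-(2-iodoethyl)-3,5,5-trimethyl-3-(2-oxopropyl)hexanedioate | COC(=O)C[C@@](C)(CC(C)=O)[C@H](CCI)C(C)(C)C(=O)OCC[Si](C)(C)C
F4 | step 14 | alkylzinc iodide from F3 | COC(=O)C[C@@](C)(CC(C)=O)[C@H](CC[Zn]I)C(C)(C)C(=O)OCC[Si](C)(C)C
F5 | step 14 | 2-bromo-5-[(4R)-2,2-dimethyl-1,3-dioxolan-4-yl]furan | CC1(C)OC[C@@H](O1)c1ccc(Br)o1
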